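The reading due at 150 h is what the alpha flask is waiting for, and its c(Sub) at the start is higher than in any finished run, so what it will hold has to be reckoned from those runs.

| flask | Sub | Cat | time |
|---|---|---|---|
| zeta | 0.200 M | 4.00 × 10⁻⁴ M |  |
| gamma | 0.0800 M | 4.00 × 10⁻⁴ M |  |
| beta | 0.100 M | 4.00 × 10⁻⁴ M |  |
| alpha | 0.600 M | 0.00120 M | 150 h |

| run | time / h | [Prd] / M |
|---|---|---|
| zeta run | 8.5 | 0.0434 |
| zeta run | 26 | 0.0701 |
| zeta run | 49 | 0.0951 |
| zeta run | 78 | 0.1160 |
| zeta run | 110 | 0.1364 |
| zeta run | 150 | 0.1564 |
| gamma run | 8.5 | 0.0109 |
| gamma run | 26 | 0.0223 |
| gamma run | 49 | 0.0310 |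
| gamma run | 78 | 0.0434 |
| gamma run | 110 | 0.0501 |
| gamma run | 150 | 0.0604 |
| beta run | 8.5 | 0.0139 |
| beta run | 26 | 0.0286 |
| beta run | 49 | 0.0400 |
| beta run | 78 | 0.0555 |
| beta run | 110 | 0.0638 |
| beta run | 150 | 0.0742 |

(scatter of a reading: 0.001 M)

- Overall: Sub -> Prd, with Cat as catalyst.
- Constant volume, constant temperature.
- What is held in complexes is read along with the free species.
- An order is taken over about fifteen percent of the charge, up and down.

- the exponent of [Sub] in the starting rate at the charge of the zeta run (at the point where two percent of the Sub have become Prd) (one fixed amount of Prd, the same in the runs compared)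
- the gamma run starts with 0.120 M less of Sub than the zeta run, and with no Prd. Compared where both hold the same amount of Sub, once fifteen percent of what the gamma run was charged with has turned into Prd, is the gamma run faster, slower or alike (within a tenth)?
- Prd in the alpha run at 150 h, as a share of the Sub charged

Late in each run, Sub falls as a first-order decay. The zeta run gives 0.00869 h⁻¹ between 49 h and 150 h, the gamma run 0.00907 h⁻¹ and the beta run 0.00836 h⁻¹. Run back to time zero, the zeta line meets c(Sub) at 0.161 M, less than the charge of 0.200 M, and that gap is an early burst.

Suppose the burst goes with the square of c(Sub) and with the Cat charged, over a fixed active time. The reciprocal of c(Sub) then rises in proportion to the Cat charge, which defines the burst constant, the rise in that reciprocal across the burst per unit of Cat charged: 3070 M⁻². This is an assumption fitted to the zeta run, because in the gamma and beta runs running back turns a scatter of 0.001 M into a larger one of 0.00368 M.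

For the alpha flask, the burst constant puts c(Sub) after the burst at an estimated 0.187 M, and the late decay takes that to an estimated 0.0508 M at the reading, so this reckoning expects 91.5 % of the charge as Prd. It holds the late constant unchanged by c(Cat), which runs each charged with 4.00 × 10⁻⁴ M cannot test. The flask should stay closed and at its temperature, since both constants were read under those conditions.

The forecast gives an exponent of 1.6 for c(Sub) at the charge of the zeta run, calls the gamma run faster, and puts the alpha flask at 96 %, a share higher than that of this reckoning, noting that “The catalyst order is untested, so I shade this down”.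

The alpha flask gives 91.0 % of its charge as Prd at 150 h, which leaves 0.0540 M of that charge in forms other than Prd; at the charge of the zeta run the exponent of c(Sub) is 1.8, and the gamma run is faster than the zeta run, with a rate ratio of 1.3 where both hold the same amount of Sub.

    Cat + Sub ⇌ Cat.Sub, settled at all times (0.7070 M⁻¹)
    Cat.Sub + Sub ⇌ Cat.Sub2, settled at all times (2.640 M⁻¹)
    Cat.Sub2 → Prd + Cat.Sub (314.6 h⁻¹)
    Cat → L (0.1944 h⁻¹)
    Sub → Prd (0.008640 h⁻¹)

On the gamma run, the burst constant from the zeta run puts c(Sub) after the burst at 0.0729 M, and the late decay from there reaches half of the gamma charge at 69.0 h, while the gamma run itself gets there at 70.0 h.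

All runs were generated by integration for substances that don't exist; scatter was added.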